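## Retrosynthetic overview

1. The target comes from its 5,7-di-O-benzyl ether by hydrogenolysis (last step).
2. The strategy rests on ring B being a 4-methoxyphenol (C2'–OH para to C5'–OMe, C4'–OMe beside it) bonded through C1', ortho to that hydroxyl, to C2 of pyranone ring C. Ring B is cut into a terminal alkyne (C1', C6'), an alkenyl(methoxy)carbene of chromium (C5', C4', C3') and one CO ligand (C2'), a Dötz benzannulation forming C5'–C6', C1'–C2' and C2'–C3'.
3. The alkyne partner, 5,7-bis(benzyloxy)-2-ethynyl-8-methoxychromone, comes from 4,6-bis(benzyloxy)-2-hydroxy-3-methoxyacetophenone and ethyl 3-(trimethylsilyl)propiolate (Claisen condensation, cyclodehydration closing O1–C2 of ring C, desilylation); the carbene partner comes from methyl vinyl ether and Cr(CO)6.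
4. The acetophenone comes from 2-methoxyresorcinol: the C5 oxygen (chromone numbering) by C–H borylation/oxidation and the acetyl group by ortho-lithiation, each on a mirror-symmetric intermediate, then chelation-controlled 7-O-benzylation, so that 8-OMe must end beside O1.
5. Ring order: A (purchased arene), then C (step 7), then B (step 10).

Key step: step 10

Remark: the target has no stereocentre; carbonyl ligands on chromium are written in SMILES as Cr=C=O, and the η6-arene tricarbonylchromium complex of step 10 is written as the arene and a Cr(CO)3 fragment joined by a dot, because SMILES cannot express η6 bonding.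

## Route

Step 1
Reactants: 1 2-methoxybenzene-1,3-diol (2-methoxyresorcinol)
Product: 2 2-methoxy-1,3-bis(methoxymethoxy)benzene
Conditions: NaH (2.4 equiv), DMF, 0 °C; MOMCl (2.4 equiv), 0 °C → rt
Reagents that add atoms: chloromethyl methyl ether, COCCl
Why: Williamson ether synthesis on both phenoxides with the very reactive α-chloro ether should be clean, and the methoxymethyl ethers are base-stable and later direct the ortho-lithiation.

Step 2
Reactants: 2 2-methoxy-1,3-bis(methoxymethoxy)benzene
Product: 4 4-methoxy-3,5-bis(methoxymethoxy)phenol, via pinacol arylboronate 3 (not isolated)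
Conditions: [Ir(OMe)(cod)]2 (1.5 mol%), 4,4'-di-tert-butyl-2,2'-bipyridine (3 mol%), B2pin2 (1.0 equiv), THF, 80 °C; then KHSO5 (Oxone, 1.0 equiv), acetone/H2O, 0 °C → rt, 15 min
Reagents that add atoms: potassium peroxymonosulfate, [K+].[O-]S(=O)(=O)OO (the phenol oxygen); bis(pinacolato)diboron, CC1(C)OB(OC1(C)C)B1OC(C)(C)C(C)(C)O1 (boron of 3 only)
Why: Sterically governed iridium-catalysed aromatic C–H borylation should occur only at C5, the one ring C–H with no ortho substituent, and oxidation of the C–B bond then gives the phenol at that carbon (one-pot borylation/oxidation).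

Step 3
Reactants: 4 4-methoxy-3,5-bis(methoxymethoxy)phenol
Product: 5 5-(benzyloxy)-2-methoxy-1,3-bis(methoxymethoxy)benzene
Conditions: BnBr (1.1 equiv), K2CO3 (1.5 equiv), DMF, rt
Reagents that add atoms: benzyl bromide, BrCc1ccccc1
Why: Williamson ether synthesis on the only free phenol installs the benzyl group that will protect O5 of the chromone until the last step.

Step 4
Reactants: 5 5-(benzyloxy)-2-methoxy-1,3-bis(methoxymethoxy)benzene
Product: 7 1-[6-(benzyloxy)-3-methoxy-2,4-bis(methoxymethoxy)phenyl]ethan-1-one, via aryllithium 6 (not isolated)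
Conditions: n-BuLi (1.15 equiv), THF, 0 °C, 1 h; then N-methoxy-N-methylacetamide (1.3 equiv), −78 °C → rt; H2O
Reagents that add atoms: N-methoxy-N-methylacetamide, CC(=O)N(C)OC
Why: Directed ortho-metalation should lithiate the C–H flanked by the OMOM and OBn groups (the two such positions are equivalent by symmetry, so only one product is possible), and acylation with the N-methoxy-N-methylamide stops at the ketone through the stable chelated tetrahedral intermediate.

Step 5
Reactants: 7 1-[6-(benzyloxy)-3-methoxy-2,4-bis(methoxymethoxy)phenyl]ethan-1-one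
Product: 8 1-[6-(benzyloxy)-2,4-dihydroxy-3-methoxyphenyl]ethan-1-one
Conditions: 3 M HCl, MeOH, 50 °C
Reagents that add atoms: none
Why: Acid-catalysed acetal methanolysis should remove both methoxymethyl groups as dimethoxymethane while the aryl benzyl and methyl ethers are stable to dilute acid.

Step 6
Reactants: 8 1-[6-(benzyloxy)-2,4-dihydroxy-3-methoxyphenyl]ethan-1-one
Product: 9 1-[4,6-bis(benzyloxy)-2-hydroxy-3-methoxyphenyl]ethan-1-one
Conditions: BnBr (1.05 equiv), K2CO3 (1.1 equiv), acetone, reflux
Reagents that add atoms: benzyl bromide, BrCc1ccccc1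
Why: Regioselective Williamson ether synthesis should take place at the 4-hydroxyl (para to the acetyl group, more acidic and unhindered), because the 2-hydroxyl is held in a hydrogen bond to the carbonyl and flanked by OMe and acetyl.

Step 7
Reactants: 9 1-[4,6-bis(benzyloxy)-2-hydroxy-3-methoxyphenyl]ethan-1-one; 10 ethyl 3-(trimethylsilyl)prop-2-ynoate
Product: 12 5,7-bis(benzyloxy)-8-methoxy-2-[(trimethylsilyl)ethynyl]-4H-chromen-4-one, via silylated ynedione 11 (not isolated)
Conditions: LiN(SiMe3)2 (3.3 equiv), THF, −78 °C, 1 h; 10 (1.3 equiv), −78 → −20 °C; AcOH (3.5 equiv); then p-TsOH·H2O (10 mol%), toluene, 60 °C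
Reagents that add atoms: none
Why: Crossed Claisen condensation of the phenoxide/enolate dianion with the ynoate (the third equivalent of base deprotonates the β-diketone) followed by acid cyclodehydration, in which the 2-hydroxyl adds to the distal carbonyl and water is lost, should give the chromone, the silyl group shielding the alkyne terminus against conjugate addition and against closure of the enol oxygen to a 4-pyranone.

Step 8
Reactants: 12 5,7-bis(benzyloxy)-8-methoxy-2-[(trimethylsilyl)ethynyl]-4H-chromen-4-one
Product: 13 5,7-bis(benzyloxy)-2-ethynyl-8-methoxy-4H-chromen-4-one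
Conditions: AgNO3 (10 mol%), acetone/H2O/CH2Cl2, rt, dark
Reagents that add atoms: none
Why: AgNO3-catalysed protodesilylation of the alkynylsilane proceeds through a silver acetylide under neutral conditions, so no alkoxide is present that could add to the electron-poor enyne.

Step 9
Reactants: 14 methyl vinyl ether; 15 chromium hexacarbonyl, Cr(CO)6
Product: 18 pentacarbonyl[methoxy(1-methoxyethenyl)carbene]chromium, via 1-methoxyvinyllithium 16 (not isolated), via lithium acylchromate 17 (not isolated)
Conditions: 14 (2 equiv), t-BuLi (1.0 equiv), THF, −78 → 0 °C; added to 15 (1.0 equiv), Et2O/THF, 0 °C → rt; solvent removed; Me3OBF4 (1.5 equiv), CH2Cl2/H2O, 0 °C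
Reagents that add atoms: trimethyloxonium tetrafluoroborate, C[O+](C)C.F[B-](F)(F)F
Why: Fischer carbene synthesis: α-lithiation of the enol ether gives the 1-methoxyvinyl anion, which adds to a CO ligand of Cr(CO)6, and O-methylation of the resulting acyl chromate with the hard oxonium salt should give the alkoxycarbene complex.

Step 10
Reactants: 13 5,7-bis(benzyloxy)-2-ethynyl-8-methoxy-4H-chromen-4-one; 18 pentacarbonyl[methoxy(1-methoxyethenyl)carbene]chromium
Product: 20 5,7-bis(benzyloxy)-2-(2-hydroxy-4,5-dimethoxyphenyl)-8-methoxy-4H-chromen-4-one, via tricarbonylchromium arene complex 19 (not isolated)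
Conditions: 18 (2.0 equiv), THF (0.05 M), 50 °C, argon; then air, CH2Cl2, rt
Reagents that add atoms: none
Why: Dötz benzannulation: thermal loss of one CO from 18 lets the terminal alkyne of 13 insert into the Cr=C bond with its CH carbon bonding to the carbene carbon (C5'–C6'), CO insertion gives a chromium-bound dienylketene (C1'–C2'), and this closes onto the CH2 carbon of the methoxyvinyl group (C2'–C3') and tautomerises to the phenol, held first as the Cr(CO)3 complex 19 and freed by air. The closest known reaction type is the benzannulation of alkenyl(alkoxy)carbene chromium complexes, α-alkoxyalkenyl ones included, with terminal and with carbonyl-conjugated alkynes. Ring B is the only ring closed, by a thermal six-electron electrocyclisation of the dienylketene, and no stereocentre is formed. The selectivity needed is the regiochemistry of alkyne insertion, which the size difference between H and the chromon-2-yl group should secure: the larger group is placed on the carbon next to the CO-derived carbon, so the hydroxyl appears at C2', ortho to ring C, and the alkyne hydrogen at C6'. Phenol formation should be favoured over cyclopentannulation or furan formation by the alkenyl alkoxy chromium complex in THF at moderate temperature, and the phenolic oxygen (from CO) and both methoxy groups (from 18) arrive already differentiated. The alkyne is electron-poor and may insert slowly, which is why 18 is used in excess.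

Step 11
Reactants: 20 5,7-bis(benzyloxy)-2-(2-hydroxy-4,5-dimethoxyphenyl)-8-methoxy-4H-chromen-4-one
Product: 21 5,7-dihydroxy-2-(2-hydroxy-4,5-dimethoxyphenyl)-8-methoxy-4H-chromen-4-one (target)
Conditions: H2 (1 atm), 10% Pd/C, EtOAc/MeOH, rt
Reagents that add atoms: none
Why: Catalytic hydrogenolysis should cleave both aryl benzyl ethers under conditions that leave the conjugated pyranone C2=C3 bond and the three methyl ethers untouched.

## Compound list

1 | 2-methoxybenzene-1,3-diol (2-methoxyresorcinol) | COc1c(O)cccc1O | starting material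
2 | 2-methoxy-1,3-bis(methoxymethoxy)benzene | COCOc1cccc(OCOC)c1OC | intermediate
3 | 2-[4-methoxy-3,5-bis(methoxymethoxy)phenyl]-4,4,5,5-tetramethyl-1,3,2-dioxaborolane | COCOc1cc(B2OC(C)(C)C(C)(C)O2)cc(OCOC)c1OC | intermediate (not isolated)
4 | 4-methoxy-3,5-bis(methoxymethoxy)phenol | COCOc1cc(O)cc(OCOC)c1OC | intermediate
5 | 5-(benzyloxy)-2-methoxy-1,3-bis(methoxymethoxy)benzene | COCOc1cc(OCc2ccccc2)cc(OCOC)c1OC | intermediate
6 | [6-(benzyloxy)-3-methoxy-2,4-bis(methoxymethoxy)phenyl]lithium | [Li]c1c(OCOC)c(OC)c(OCOC)cc1OCc1ccccc1 | intermediate (not isolated)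
7 | 1-[6-(benzyloxy)-3-methoxy-2,4-bis(methoxymethoxy)phenyl]ethan-1-one | CC(=O)c1c(OCOC)c(OC)c(OCOC)cc1OCc1ccccc1 | intermediate
8 | 1-[6-(benzyloxy)-2,4-dihydroxy-3-methoxyphenyl]ethan-1-one | CC(=O)c1c(O)c(OC)c(O)cc1OCc1ccccc1 | intermediate
9 | 1-[4,6-bis(benzyloxy)-2-hydroxy-3-methoxyphenyl]ethan-1-one | CC(=O)c1c(O)c(OC)c(OCc2ccccc2)cc1OCc1ccccc1 | intermediate
10 | ethyl 3-(trimethylsilyl)prop-2-ynoate | CCOC(=O)C#C[Si](C)(C)C | starting material
11 | 1-[4,6-bis(benzyloxy)-2-hydroxy-3-methoxyphenyl]-5-(trimethylsilyl)pent-4-yne-1,3-dione | C[Si](C)(C)C#CC(=O)CC(=O)c1c(O)c(OC)c(OCc2ccccc2)cc1OCc1ccccc1 | intermediate (not isolated)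
12 | 5,7-bis(benzyloxy)-8-methoxy-2-[(trimethylsilyl)ethynyl]-4H-chromen-4-one | C[Si](C)(C)C#Cc1cc(=O)c2c(OCc3ccccc3)cc(OCc3ccccc3)c(OC)c2o1 | intermediate
13 | 5,7-bis(benzyloxy)-2-ethynyl-8-methoxy-4H-chromen-4-one | C#Cc1cc(=O)c2c(OCc3ccccc3)cc(OCc3ccccc3)c(OC)c2o1 | intermediate (key-step precursor)
14 | methyl vinyl ether (methoxyethene) | COC=C | starting material
15 | chromium hexacarbonyl, Cr(CO)6 | O=C=[Cr](=C=O)(=C=O)(=C=O)(=C=O)=C=O | starting material
16 | (1-methoxyethenyl)lithium | [Li]C(=C)OC | intermediate (not isolated)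
17 | lithium pentacarbonyl(2-methoxyprop-2-enoyl)chromate | [Li+].C=C(OC)C([O-])=[Cr](=C=O)(=C=O)(=C=O)(=C=O)=C=O | intermediate (not isolated)
18 | pentacarbonyl[methoxy(1-methoxyethenyl)carbene]chromium | C=C(OC)C(OC)=[Cr](=C=O)(=C=O)(=C=O)(=C=O)=C=O | intermediate (key-step precursor)
19 | tricarbonyl{η6-[ring B of 5,7-bis(benzyloxy)-2-(2-hydroxy-4,5-dimethoxyphenyl)-8-methoxy-4H-chromen-4-one]}chromium | COc1cc(O)c(-c2cc(=O)c3c(OCc4ccccc4)cc(OCc4ccccc4)c(OC)c3o2)cc1OC.O=C=[Cr](=C=O)=C=O | intermediate (not isolated)
20 | 5,7-bis(benzyloxy)-2-(2-hydroxy-4,5-dimethoxyphenyl)-8-methoxy-4H-chromen-4-one | COc1cc(O)c(-c2cc(=O)c3c(OCc4ccccc4)cc(OCc4ccccc4)c(OC)c3o2)cc1OC | intermediate (key-step product)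
21 | 5,7-dihydroxy-2-(2-hydroxy-4,5-dimethoxyphenyl)-8-methoxy-4H-chromen-4-one | COc1cc(O)c(-c2cc(=O)c3c(O)cc(O)c(OC)c3o2)cc1OC | target

## Step count and risks

Total step count: 11. Longest linear sequence: 10 steps (steps 1–8, 10 and 11, from 1 to 21); the carbene complex 18 is made in one step (step 9) on a side branch.

Steps most likely to fail:

1. Step 10 (key step). The electron-poor alkyne may insert so slowly that the carbene complex decomposes first, regiocontrol of the insertion may be eroded, or the vinylcarbene intermediate may be diverted to cyclopentadiene- or furan-type products. The carbene complex of step 9 is a prerequisite of this step and shares its fallback. The fallback is a classical flavone construction that leaves the route at 9 and rejoins it at 21. Commercial 2-hydroxy-4,5-dimethoxybenzaldehyde is benzylated (BnBr, K2CO3, DMF) to 2-(benzyloxy)-4,5-dimethoxybenzaldehyde F1. Claisen–Schmidt condensation of 9 with F1 (KOH, EtOH, rt) should give the 2'-hydroxychalcone F2. Oxidative cyclisation (I2 cat., DMSO, 120 °C) should give the tri-O-benzyl flavone F3, and hydrogenolysis of its three benzyl ethers (H2, 10% Pd/C) gives 21.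

2. Step 7. The enolate or the amide base may add in conjugate fashion to the ynoate instead of substituting at the acyl carbon, the silyl group may be lost to lithium ethoxide, or the enol oxygen may close onto the alkyne to a 4-pyranone instead of the phenol closing onto the carbonyl. The fallback sets out from 9 and rejoins the route at 13, bypassing step 8. Claisen condensation of 9 with diethyl oxalate (NaOEt, EtOH) and acid cyclodehydration (HCl, EtOH) should give the ethyl chromone-2-carboxylate F4. NaBH4 (MeOH/THF, 0 °C) reduces the activated ester to the 2-(hydroxymethyl)chromone F5, and MnO2 (CH2Cl2) oxidises it to the chromone-2-carbaldehyde F6. Seyferth–Gilbert homologation of F6 with dimethyl (1-diazo-2-oxopropyl)phosphonate (K2CO3, MeOH/THF, 0 °C, short contact time) gives 13.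

3. Step 4. Deprotonation at the benzylic CH2 (followed by Wittig rearrangement) may compete with ring lithiation, or the hindered aryllithium may enolise the acetamide and return 5. The fallback sets out from 5 and rejoins the route at 8. The methoxymethyl groups are removed first (3 M HCl, MeOH, 50 °C) to give the symmetric resorcinol 5-(benzyloxy)-2-methoxybenzene-1,3-diol F7. Hoesch acylation (MeCN, ZnCl2, HCl gas, Et2O, 0 °C) at either of its two equivalent ring positions gives the ketiminium chloride F8, which is hydrolysed in hot water to 8.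

Further compounds
F1 | step 10 | 2-(benzyloxy)-4,5-dimethoxybenzaldehyde | COc1cc(C=O)c(OCc2ccccc2)cc1OC
F2 | step 10 | (E)-1-[4,6-bis(benzyloxy)-2-hydroxy-3-methoxyphenyl]-3-[2-(benzyloxy)-4,5-dimethoxyphenyl]prop-2-en-1-one | COc1cc(/C=C/C(=O)c2c(O)c(OC)c(OCc3ccccc3)cc2OCc2ccccc2)c(OCc2ccccc2)cc1OC
F3 | step 10 | 5,7-bis(benzyloxy)-2-[2-(benzyloxy)-4,5-dimethoxyphenyl]-8-methoxy-4H-chromen-4-one | COc1cc(OCc2ccccc2)c(-c2cc(=O)c3c(OCc4ccccc4)cc(OCc4ccccc4)c(OC)c3o2)cc1OC
F4 | step 7 | ethyl 5,7-bis(benzyloxy)-8-methoxy-4-oxo-4H-chromene-2-carboxylate | CCOC(=O)c1cc(=O)c2c(OCc3ccccc3)cc(OCc3ccccc3)c(OC)c2o1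
F5 | step 7 | 5,7-bis(benzyloxy)-2-(hydroxymethyl)-8-methoxy-4H-chromen-4-one | OCc1cc(=O)c2c(OCc3ccccc3)cc(OCc3ccccc3)c(OC)c2o1
F6 | step 7 | 5,7-bis(benzyloxy)-8-methoxy-4-oxo-4H-chromene-2-carbaldehyde | O=Cc1cc(=O)c2c(OCc3ccccc3)cc(OCc3ccccc3)c(OC)c2o1
F7 | step 4 | 5-(benzyloxy)-2-methoxybenzene-1,3-diol | COc1c(O)cc(OCc2ccccc2)cc1O
F8 | step 4 | 1-[6-(benzyloxy)-2,4-dihydroxy-3-methoxyphenyl]ethan-1-iminium chloride | CC(=[NH2+])c1c(O)c(OC)c(O)cc1OCc1ccccc1.[Cl-]
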